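**Retrosynthetic overview**
- The C3 ester is cut to (2E,4E,6E)-5-methyldodeca-2,4,6-trienoic acid 26 and the decalin alcohol 20; the C4 methyl comes from an exocyclic methylene by 3-OH-directed hydrogenation.
- The C8 ketone, C7=C11 and C12-OH come from a C8 methyl dienol ether by singlet-oxygen [4+2]; the dioxine ring fixes CH2OH cis to C8.
- Ring A (C1=C2) comes from ring-rearrangement metathesis of a bicyclo[2.2.2]octene, which also turns C11 into the isopropenyl carbon.
- Feature the strategy rests on: C9, C8, C7, C11, C13, C1 and C10 (vicinal C8/C9 oxygens included) are the seven carbons of creosol, and quaternary C5 is the α-carbon of an isopropenyl ketone (C6 = CH2, C14 = methyl, C4 = carbonyl, C3 = carbinol).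
- Ring order: ring B first (step 6, as a bicyclo[2.2.2]octenone), then ring A (step 9).

Key step: step 6

Remarks on the chemistry: eremophilane numbering (C1 to C15) is used for all ring compounds. (R)-But-3-ene-1,2-diol of high enantiopurity is taken as purchasable. The C3 oxygen is carried as a 4-methoxybenzyl (PMB) ether rather than a silyl ether, so that it can be freed by DDQ while the C9 and C12 silyl ethers stay.

**Step 1**
Reactants: 1 (R)-but-3-ene-1,2-diol
Product: 2 (4R)-4-ethenyl-2-(4-methoxyphenyl)-1,3-dioxolane (both C2 epimers)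
Conditions: 4-MeOC6H4CH(OMe)2, PPTS (cat.), CH2Cl2, rt
Reagents that add atoms: 4-methoxybenzaldehyde dimethyl acetal, COc1ccc(C(OC)OC)cc1
Why: Acid-catalysed transacetalisation closes the five-membered benzylidene acetal without touching the carbinol centre; the acetal carbon forms as both epimers, which does not matter because it becomes a CH2 in step 2.

**Step 2**
Reactants: 2 (4R)-4-ethenyl-2-(4-methoxyphenyl)-1,3-dioxolane
Product: 3 (R)-2-[(4-methoxybenzyl)oxy]but-3-en-1-ol
Conditions: iBu2AlH, CH2Cl2, −78 to 0 °C; Rochelle salt work-up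
Reagents that add atoms: none
Why: Reductive acetal opening: aluminium binds the less hindered primary oxygen and hydride goes to the oxocarbenium carbon, so the PMB group stays on the secondary oxygen.

**Step 3**
Reactants: 3 (R)-2-[(4-methoxybenzyl)oxy]but-3-en-1-ol
Product: 4 (R)-2-[(4-methoxybenzyl)oxy]but-3-enal
Conditions: Dess–Martin periodinane, NaHCO3, CH2Cl2, 0 °C; used at once
Reagents that add atoms: none
Why: Dess–Martin oxidation is base-free, so the α-alkoxy β,γ-unsaturated aldehyde should neither epimerise nor move into conjugation.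

**Step 4**
Reactants: 4 (R)-2-[(4-methoxybenzyl)oxy]but-3-enal; 5 isopropenylmagnesium bromide
Product: 6 (4R)-4-[(4-methoxybenzyl)oxy]-2-methylhexa-1,5-dien-3-ol (both C3 epimers)
Conditions: THF, −78 °C; then aq. NH4Cl
Reagents that add atoms: none
Why: Grignard 1,2-addition to the aldehyde at low temperature; the new carbinol centre is oxidised away in step 5, so its configuration is irrelevant.

**Step 5**
Reactants: 6 (4R)-4-[(4-methoxybenzyl)oxy]-2-methylhexa-1,5-dien-3-ol
Product: 7 (R)-4-[(4-methoxybenzyl)oxy]-2-methylhexa-1,5-dien-3-one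
Conditions: Dess–Martin periodinane, NaHCO3, CH2Cl2, 0 °C to rt
Reagents that add atoms: none
Why: Dess–Martin oxidation of the allylic alcohol under buffered neutral conditions keeps the doubly activated C–H next to the ketone configurationally intact.

**Step 6**
Reactants: 7 (R)-4-[(4-methoxybenzyl)oxy]-2-methylhexa-1,5-dien-3-one; 8 creosol (2-methoxy-4-methylphenol)
Product: 10 endo cycloadduct (bicyclo[2.2.2]oct-5-en-2-one; C9 ketone; C8 dimethyl ketal; quaternary C5 with the acyl group syn to the C1=C11 bridge), via 6,6-dimethoxy-4-methylcyclohexa-2,4-dienone 9 (not isolated)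
Conditions: PhI(OAc)2, MeOH, 0 °C to rt; 8 added slowly (excess) to 7 and the oxidant
Reagents that add atoms: methanol, CO
Why: PhI(OAc)2 dearomatises 8 in methanol to the ortho-quinone monoketal 9, whose dienone adds across the enone alkene of 7 in a concerted, asynchronous [4+2] cycloaddition; the closest known type is the Diels–Alder trapping of in situ masked ortho-benzoquinones by α-substituted acrylic dienophiles. Ring B (C5–C10) closes in this single intermolecular [4+2] event by forming C5–C10 and C6–C7, and appears as the cyclohexane of a bicyclo[2.2.2]octenone whose C1=C11 bridge is later opened. Regiochemistry follows the polarisation of both partners: the acyl-bearing C5 joins the dienone terminus next to the carbonyl (C10) and the CH2 terminus joins the carbon next to the ketal (C7). C5 is set by the endo rule (acyl under the diene, so syn to the C1=C11 bridge, with the methyl toward the C8/C9 bridge), and C7 and C10 follow from suprafacial addition, so the three new centres are fixed relative to one another. Their absolute sense rests on C3 alone: allylic strain with the α-methyl should hold C3–H in the enone plane, the ether and vinyl groups then flank the two faces, and addition anti to the larger 4-methoxybenzyloxy group leads to 10; this bias is expected to be modest, the diastereomer with the mirror-image bicycle is separable, and enantiopurity is that of 1. Slow generation of 9 in the presence of 7 keeps dienone dimerisation in check.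

**Step 7**
Reactants: 10 endo cycloadduct
Product: 11 C9 carbinol (hydroxyl on the side of the C5 methyl, anti to the C1=C11 bridge)
Conditions: NaBH4, MeOH/CH2Cl2, −40 °C
Reagents that add atoms: none
Why: Borohydride reduction should pick the strained, doubly α-oxygenated C9 ketone over the neopentyl C4 ketone; the C5 methyl covers one face, so hydride enters from the alkene-bridge face and places the hydroxyl syn to the C5 methyl, as in the target.

**Step 8**
Reactants: 11 C9 carbinol
Product: 12 C9 triethylsilyl ether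
Conditions: Et3SiOTf, 2,6-lutidine, CH2Cl2, −78 to 0 °C
Reagents that add atoms: triethylsilyl trifluoromethanesulfonate, CC[Si](CC)(CC)OS(=O)(=O)C(F)(F)F
Why: Silyl triflate with a hindered pyridine base silylates the crowded secondary alcohol without enolising the C4 ketone or ionising the ketal.

**Step 9**
Reactants: 12 C9 triethylsilyl ether
Product: 13 cis-decalin ketone (C1=C2; C3 OPMB; C4 ketone; C5 methyl; C7 isopropenyl; C8 dimethyl ketal; C9 OSiEt3)
Conditions: second-generation Grubbs catalyst RuCl2(=CHPh)(H2IMes)(PCy3), ethylene (1 atm), 1,4-benzoquinone (cat.), toluene, 60 °C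
Reagents that add atoms: none
Why: Ring-rearrangement metathesis: strain release opens the bicyclic C1=C11 alkene (C11 becomes a methylidene) and the C1 alkylidene closes onto the C3 vinyl group; the endo acyl group puts C4 and C1 on the same face of ring B, so only the cis-fused ring A can form, and benzoquinone is there to suppress hydride-mediated alkene migration.

**Step 10**
Reactants: 13 cis-decalin ketone
Product: 14 C4 exocyclic methylene compound
Conditions: Cp2TiMe2, toluene/THF, 70 °C, dark
Reagents that add atoms: dimethyltitanocene, C[Ti](C)(C1C=CC=C1)C1C=CC=C1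
Why: Petasis methylenation by Cp2Ti=CH2 is non-basic, so the hindered ketone is olefinated without epimerising C3 or moving C1=C2 into conjugation.

**Step 11**
Reactants: 14 C4 exocyclic methylene compound
Product: 15 C8 methyl dienol ether (C8(OMe)=C7–C11(Me)=C12H2)
Conditions: Me3SiOTf, iPr2NEt, CH2Cl2, −20 °C to rt
Reagents that add atoms: none
Why: Silyl-triflate-mediated ketal-to-enol-ether elimination: ionisation gives the C8 oxocarbenium ion and the amine removes the allylic C7–H, which is favoured over C9–H because it gives the conjugated diene; C7 becomes trigonal.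

**Step 12**
Reactants: 15 C8 methyl dienol ether
Product: 17 (Z)-γ-hydroxy enone (C8 ketone; C7=C11; C12 hydroxyl cis to C8), via alkoxy endoperoxide 16 (not isolated)
Conditions: O2, tetraphenylporphyrin (cat.), visible light, CH2Cl2, −78 °C; then thiourea, MeOH, −78 °C to rt
Reagents that add atoms: dioxygen, O=O
Why: Singlet-oxygen [4+2] photooxygenation of the electron-rich 1-alkoxy diene joins O to C8 and C12, thiourea reduces the O–O bond and the C8 hemiketal loses methanol; the dioxine ring holds C12–O cis to C8, which fixes the alkene geometry.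

**Step 13**
Reactants: 17 (Z)-γ-hydroxy enone
Product: 18 C12 tert-butyldimethylsilyl ether
Conditions: tBuMe2SiCl, imidazole, CH2Cl2, 0 °C
Reagents that add atoms: tert-butyldimethylsilyl chloride, CC(C)(C)[Si](C)(C)Cl
Why: Base-mediated silylation of the only free, primary hydroxyl; this also blocks acid-triggered closure of the (Z)-hydroxy enone to a furan.

**Step 14**
Reactants: 18 C12 tert-butyldimethylsilyl ether
Product: 19 C3 carbinol (C1=C2; C4=CH2; C9 OSiEt3; C12 OSitBuMe2)
Conditions: DDQ, CH2Cl2/pH 7 buffer, 0 °C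
Reagents that add atoms: none
Why: Oxidative PMB cleavage by DDQ goes through the electron-rich arene, so both silyl ethers and the enone are left alone; limiting the oxidant and the temperature should spare the liberated bis-allylic alcohol.

**Step 15**
Reactants: 19 C3 carbinol
Product: 20 ring-A-saturated alcohol (C3 OH; C4 methyl cis to the C5 methyl; C9 OSiEt3; C12 OSitBuMe2)
Conditions: H2 (1 atm), [Ir(cod)(PCy3)(py)]PF6 (cat.), CH2Cl2, 0 °C to rt
Reagents that add atoms: none
Why: Hydroxyl-directed hydrogenation: the 3-OH binds iridium and delivers hydrogen to its own face of C4=CH2, so C4–H ends syn to the hydroxyl and the methyl cis to the C5 methyl; C1=C2 is reduced in the same way, while the tetrasubstituted, electron-poor C7=C11 with no free hydroxyl nearby should remain.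

**Step 16**
Reactants: 21 (E)-non-3-en-2-one
Product: 22 ethyl (2E,4E)-3-methyldeca-2,4-dienoate
Conditions: (EtO)2P(O)CH2CO2Et, NaH, THF, 0 °C to reflux
Reagents that add atoms: triethyl phosphonoacetate, CCOC(=O)CP(=O)(OCC)OCC
Why: Horner–Wadsworth–Emmons olefination of the methyl ketone places the ester trans to the larger alkenyl group; the minor (2Z) isomer would be removed by chromatography.

**Step 17**
Reactants: 22 ethyl (2E,4E)-3-methyldeca-2,4-dienoate
Product: 23 (2E,4E)-3-methyldeca-2,4-dien-1-ol
Conditions: iBu2AlH, CH2Cl2, −78 °C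
Reagents that add atoms: none
Why: 1,2-Reduction of the conjugated ester by the aluminium hydride gives the allylic alcohol without touching the diene.

**Step 18**
Reactants: 23 (2E,4E)-3-methyldeca-2,4-dien-1-ol
Product: 25 ethyl (2E,4E,6E)-5-methyldodeca-2,4,6-trienoate, via (2E,4E)-3-methyldeca-2,4-dienal 24 (not isolated)
Conditions: MnO2, Ph3P=CHCO2Et, CH2Cl2, rt
Reagents that add atoms: ethyl (triphenylphosphoranylidene)acetate, CCOC(=O)C=P(c1ccccc1)(c1ccccc1)c1ccccc1
Why: Allylic oxidation by MnO2 with in situ Wittig trapping by the stabilised ylide gives the (E)-enoate and avoids handling the isomerisation-prone dienal.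

**Step 19**
Reactants: 25 ethyl (2E,4E,6E)-5-methyldodeca-2,4,6-trienoate
Product: 26 (2E,4E,6E)-5-methyldodeca-2,4,6-trienoic acid
Conditions: LiOH, THF/MeOH/H2O, rt; then 1 M HCl, 0 °C
Reagents that add atoms: lithium hydroxide, [Li+].[OH-]
Why: Saponification of the ethyl ester; the all-E trienoate is not expected to isomerise under these mild conditions.

**Step 20**
Reactants: 20 ring-A-saturated alcohol; 26 (2E,4E,6E)-5-methyldodeca-2,4,6-trienoic acid
Product: 28 bis-silyl ether of the target (C3 trienoate; C9 OSiEt3; C12 OSitBuMe2), via mixed 2,4,6-trichlorobenzoic anhydride 27 (not isolated)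
Conditions: 2,4,6-Cl3C6H2COCl, Et3N, THF, rt; then 20, DMAP, toluene, rt
Reagents that add atoms: none
Why: Yamaguchi esterification: the hindered mixed anhydride transfers only the trienoyl group to the single free, secondary C3 hydroxyl with retention at C3.

**Step 21**
Reactants: 28 bis-silyl ether of the target
Product: 29 target CNP0226738.1
Conditions: HF·pyridine, pyridine, THF, 0 °C to rt
Reagents that add atoms: none
Why: Buffered fluoride desilylation removes the triethylsilyl and primary tert-butyldimethylsilyl ethers without hydrolysing the trienoate, and the excess pyridine should prevent acid-driven furan formation from the (Z)-hydroxy enone.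

**Compound list**
1 | (R)-but-3-ene-1,2-diol | C=C[C@@H](O)CO | starting material
2 | (4R)-4-ethenyl-2-(4-methoxyphenyl)-1,3-dioxolane (C2 epimers) | C=C[C@@H]1COC(c2ccc(OC)cc2)O1 | intermediate
3 | (R)-2-[(4-methoxybenzyl)oxy]but-3-en-1-ol | C=C[C@@H](OCc1ccc(OC)cc1)CO | intermediate
4 | (R)-2-[(4-methoxybenzyl)oxy]but-3-enal | C=C[C@@H](OCc1ccc(OC)cc1)C=O | intermediate
5 | isopropenylmagnesium bromide | CC(=C)[Mg]Br | starting material
6 | (4R)-4-[(4-methoxybenzyl)oxy]-2-methylhexa-1,5-dien-3-ol (C3 epimers) | C=C(C)C(O)[C@H](OCc1ccc(OC)cc1)C=C | intermediate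
7 | (R)-4-[(4-methoxybenzyl)oxy]-2-methylhexa-1,5-dien-3-one | C=C(C)C(=O)[C@H](OCc1ccc(OC)cc1)C=C | intermediate
8 | creosol (2-methoxy-4-methylphenol) | COc1cc(C)ccc1O | starting material
9 | 6,6-dimethoxy-4-methylcyclohexa-2,4-dienone | COC1(OC)C=C(C)C=CC1=O | intermediate
10 | endo cycloadduct: 3,3-dimethoxy-5,7-dimethyl-7-[(2R)-2-(4-methoxybenzyloxy)but-3-enoyl]bicyclo[2.2.2]oct-5-en-2-one, acyl syn to the alkene bridge | C=C[C@@H](OCc1ccc(OC)cc1)C(=O)[C@@]2(C)C[C@H]3C(C)=C[C@@H]2C(=O)C3(OC)OC | intermediate
11 | C9 carbinol of 10, hydroxyl syn to the C5 methyl | C=C[C@@H](OCc1ccc(OC)cc1)C(=O)[C@@]2(C)C[C@H]3C(C)=C[C@@H]2[C@@H](O)C3(OC)OC | intermediate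
12 | C9 triethylsilyl ether of 11 | C=C[C@@H](OCc1ccc(OC)cc1)C(=O)[C@@]2(C)C[C@H]3C(C)=C[C@@H]2[C@@H](O[Si](CC)(CC)CC)C3(OC)OC | intermediate
13 | cis-decalin ketone: C1=C2, 3-OPMB, 4-oxo, 5-methyl, 7-isopropenyl, 8,8-dimethoxy, 9-OSiEt3 (C5-Me, C10-H and C9-O on one face; C3-O and C7-isopropenyl on the other) | COc1ccc(CO[C@@H]2C=C[C@@H]3[C@@H](O[Si](CC)(CC)CC)C(OC)(OC)[C@H](C(C)=C)C[C@]3(C)C2=O)cc1 | intermediate
14 | C4 exocyclic methylene analogue of 13 | COc1ccc(CO[C@@H]2C=C[C@@H]3[C@@H](O[Si](CC)(CC)CC)C(OC)(OC)[C@H](C(C)=C)C[C@]3(C)C2=C)cc1 | intermediate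
15 | C8 methyl dienol ether (8-methoxy-7,11(12)-diene) | COc1ccc(CO[C@@H]2C=C[C@@H]3[C@@H](O[Si](CC)(CC)CC)C(OC)=C(C(C)=C)C[C@]3(C)C2=C)cc1 | intermediate
16 | alkoxy endoperoxide (3,6-dihydro-1,2-dioxine fused at C7–C8; C8 configuration not assigned) | COc1ccc(CO[C@@H]2C=C[C@@H]3[C@@H](O[Si](CC)(CC)CC)C4(OC)OOCC(C)=C4C[C@]3(C)C2=C)cc1 | intermediate
17 | (Z)-γ-hydroxy enone: 8-oxo, C7=C11, 12-hydroxy | COc1ccc(CO[C@@H]2C=C[C@@H]3[C@@H](O[Si](CC)(CC)CC)C(=O)/C(=C(/C)CO)C[C@]3(C)C2=C)cc1 | intermediate
18 | C12 tert-butyldimethylsilyl ether of 17 | COc1ccc(CO[C@@H]2C=C[C@@H]3[C@@H](O[Si](CC)(CC)CC)C(=O)/C(=C(/C)CO[Si](C)(C)C(C)(C)C)C[C@]3(C)C2=C)cc1 | intermediate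
19 | C3 carbinol (PMB removed) | O[C@@H]1C=C[C@@H]2[C@@H](O[Si](CC)(CC)CC)C(=O)/C(=C(/C)CO[Si](C)(C)C(C)(C)C)C[C@]2(C)C1=C | intermediate
20 | ring-A-saturated alcohol: 3-OH, 4-methyl cis to 5-methyl | O[C@@H]1CC[C@@H]2[C@@H](O[Si](CC)(CC)CC)C(=O)/C(=C(/C)CO[Si](C)(C)C(C)(C)C)C[C@]2(C)[C@H]1C | intermediate
21 | (E)-non-3-en-2-one | CCCCC/C=C/C(C)=O | starting material
22 | ethyl (2E,4E)-3-methyldeca-2,4-dienoate | CCCCC/C=C/C(C)=C/C(=O)OCC | intermediate
23 | (2E,4E)-3-methyldeca-2,4-dien-1-ol | CCCCC/C=C/C(C)=C/CO | intermediate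
24 | (2E,4E)-3-methyldeca-2,4-dienal | CCCCC/C=C/C(C)=C/C=O | intermediate
25 | ethyl (2E,4E,6E)-5-methyldodeca-2,4,6-trienoate | CCCCC/C=C/C(C)=C/C=C/C(=O)OCC | intermediate
26 | (2E,4E,6E)-5-methyldodeca-2,4,6-trienoic acid | CCCCC/C=C/C(C)=C/C=C/C(=O)O | intermediate
27 | mixed anhydride of 26 with 2,4,6-trichlorobenzoic acid | CCCCC/C=C/C(C)=C/C=C/C(=O)OC(=O)c1c(Cl)cc(Cl)cc1Cl | intermediate
28 | 9-O-triethylsilyl, 12-O-tert-butyldimethylsilyl ether of the target | CCCCC/C=C/C(C)=C/C=C/C(=O)O[C@@H]1CC[C@@H]2[C@@H](O[Si](CC)(CC)CC)C(=O)/C(=C(/C)CO[Si](C)(C)C(C)(C)C)C[C@]2(C)[C@H]1C | intermediate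
29 | CNP0226738.1: (3R,4R,5R,9R,10S,7(11)Z)-9,12-dihydroxy-8-oxoeremophil-7(11)-en-3-yl (2E,4E,6E)-5-methyldodeca-2,4,6-trienoate (eremophilane numbering) | CCCCC/C=C/C(C)=C/C=C/C(=O)O[C@@H]1CC[C@@H]2[C@@H](O)C(=O)/C(=C(/C)CO)C[C@]2(C)[C@H]1C | target

**Step count and risks**
Total steps: 21. Longest linear sequence: 17 (steps 1 to 15, then 20 and 21); the acid 26 takes 4 steps (16 to 19).

Steps most likely to fail:

1. Step 6 (key cycloaddition). What may go wrong: weak or reversed facial discrimination by the C3 ether, because the C3–C4 bond is free to rotate, so that little of 10 forms. Fallback: the C3 oxygen is made bulkier and non-coordinating for the cycloaddition and exchanged afterwards. Setting out from 1, bis-silylation (tBuMe2SiCl, imidazole) gives (R)-3,4-bis(tert-butyldimethylsilyloxy)but-1-ene F1. Selective cleavage of the primary silyl ether (HF·pyridine, pyridine, THF, 0 °C) gives (R)-2-(tert-butyldimethylsilyloxy)but-3-en-1-ol F2. Dess–Martin oxidation gives the aldehyde F3, addition of 5 gives the carbinol F4, and a second Dess–Martin oxidation gives the silyl enone F5. Cycloaddition with 9 generated from 8, as in step 6, gives the silyl adduct F6. HF·pyridine in MeCN frees the α-hydroxy ketone F7, and 4-methoxybenzyl trichloroacetimidate with catalytic La(OTf)3 comes back to 10.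

2. Step 9 (ring-rearrangement metathesis). What may go wrong: the trisubstituted bridge alkene is not opened, or a ruthenium hydride moves C1=C2 into conjugation with the C4 ketone. Fallback: ring opening is done by oxidative cleavage and ring A is closed by ordinary ring-closing metathesis of two vinyl groups. Setting out from 12, ozonolysis at −78 °C to a Sudan red end point, then Me2S, gives the keto aldehyde F8; the electron-rich, strained trisubstituted alkene should react before the vinyl group. Excess Cp2TiMe2 (toluene, 70 °C) methylenates the C1 aldehyde, the C11 methyl ketone and the C4 ketone to give the tetraene F9. RuCl2(=CHPh)(H2IMes)(PCy3) in CH2Cl2 at 40 °C then joins the C1 and C2 vinyl groups with loss of ethylene and comes back at 14, so step 10 is no longer needed.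

3. Step 12 (photooxygenation). What may go wrong: ene reaction or dioxetane formation at the enol ether instead of [4+2] addition, or fragmentation of the alkoxy endoperoxide before reduction. Fallback: electrophilic γ-bromination of the dienol ether and oxygen substitution. Setting out from 15, N-bromosuccinimide in THF/H2O with NaHCO3 at 0 °C gives the γ-bromo enone F10. CsOAc in DMF gives the allylic acetate F11, and K2CO3 in MeOH at 0 °C comes back to 17. In this variant no ring fixes the alkene geometry: a Z/E mixture is expected, the Z isomer would be separated and the E isomer re-equilibrated with catalytic I2 and light.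

**Further compounds**
F1 | step 6 | (R)-3,4-bis(tert-butyldimethylsilyloxy)but-1-ene | C=C[C@@H](O[Si](C)(C)C(C)(C)C)CO[Si](C)(C)C(C)(C)C
F2 | step 6 | (R)-2-(tert-butyldimethylsilyloxy)but-3-en-1-ol | C=C[C@@H](O[Si](C)(C)C(C)(C)C)CO
F3 | step 6 | (R)-2-(tert-butyldimethylsilyloxy)but-3-enal | C=C[C@@H](O[Si](C)(C)C(C)(C)C)C=O
F4 | step 6 | (4R)-4-(tert-butyldimethylsilyloxy)-2-methylhexa-1,5-dien-3-ol (C3 epimers) | C=C(C)C(O)[C@H](O[Si](C)(C)C(C)(C)C)C=C
F5 | step 6 | (R)-4-(tert-butyldimethylsilyloxy)-2-methylhexa-1,5-dien-3-one | C=C(C)C(=O)[C@H](O[Si](C)(C)C(C)(C)C)C=C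
F6 | step 6 | silyl analogue of cycloadduct 10 | C=C[C@@H](O[Si](C)(C)C(C)(C)C)C(=O)[C@@]1(C)C[C@H]2C(C)=C[C@@H]1C(=O)C2(OC)OC
F7 | step 6 | 3,3-dimethoxy-5,7-dimethyl-7-[(2R)-2-hydroxybut-3-enoyl]bicyclo[2.2.2]oct-5-en-2-one (endo) | C=C[C@@H](O)C(=O)[C@@]1(C)C[C@H]2C(C)=C[C@@H]1C(=O)C2(OC)OC
F8 | step 9 | ring-B keto aldehyde from ozonolysis of 12 (C1 aldehyde on C10, acetyl on C7) | C=C[C@@H](OCc1ccc(OC)cc1)C(=O)[C@@]2(C)C[C@@H](C(C)=O)C(OC)(OC)[C@H](O[Si](CC)(CC)CC)[C@H]2C=O
F9 | step 9 | tetraene from triple methylenation of F8 | C=C[C@@H](OCc1ccc(OC)cc1)C(=C)[C@@]2(C)C[C@@H](C(C)=C)C(OC)(OC)[C@H](O[Si](CC)(CC)CC)[C@H]2C=C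
F10 | step 12 | (Z)-γ-bromo enone (12-bromo analogue of 17) | COc1ccc(CO[C@@H]2C=C[C@@H]3[C@@H](O[Si](CC)(CC)CC)C(=O)/C(=C(/C)CBr)C[C@]3(C)C2=C)cc1
F11 | step 12 | (Z)-γ-acetoxy enone (12-O-acetate of 17) | COc1ccc(CO[C@@H]2C=C[C@@H]3[C@@H](O[Si](CC)(CC)CC)C(=O)/C(=C(/C)COC(C)=O)C[C@]3(C)C2=C)cc1
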